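Time did little in the two earlier runs. On Tuesday's run, monomer in chains read 37.1% at 2.50 d and 36.9% at 10.0 d. On Monday's it read 59.5% at 1.25 d and 59.0% at 10.0 d, with a scatter of 0.5 percentage points per reading. So in both runs growth was over before the first reading, and each run gave one plateau.

all flasks: free monomer 2.4 M
- Tuesday's: transfer agent 0.24 M; pre-initiator 94 mM; run made earlier
- Monday's: transfer agent 0.24 M; pre-initiator 150 mM; run made earlier
- ochre: transfer agent 0.240 M; pre-initiator 120 mM; time 10 d
- blue: transfer agent 0.240 M; pre-initiator 200 mM; time 10 d

- Tuesday's (time / d: monomer in chains / %): 2.50: 37.1; 5.00: 37.1; 8.00: 37.0; 10.0: 36.9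
- Monday's (time / d: monomer in chains / %): 1.25: 59.5; 4.00: 58.7; 6.00: 59.1; 10.0: 59.0

(standard deviation of a reading: 0.5 percentage points)

- the average divides the monomer in chains by the number of chains begun, living and dead together
- the earlier runs do not show the number of chains; that part of a forecast is a guess

- which of the two ends with the longer chains by the average number of monomer units in a chain (chains begun, living or dead) ("neither" if they lie within 10%) (ochre / blue / neither)
- average number of monomer units in a chain (chains begun, living or dead) at the end, ochre
- average number of monomer units in a chain (chains begun, living or dead) at the end, blue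

The two runs had the same charges of free monomer and transfer agent and differed in pre-initiator, whose charge rose by a factor of 1.60. The final reading rose by a factor of 1.60, so I divided the plateau by the pre-initiator charged. Tuesday's run gave 9.42 and Monday's 9.44. Their mean, Y = 9.43, is the yield per pre-initiator: monomer units taken into chains for each pre-initiator charged.

For ochre, Y gave 47.2% of the free monomer charged in chains, and for blue 78.6%. The length n is monomer in chains divided by chains begun, and the readings show no chains, so the next step was my judgement. The plateau followed pre-initiator at a fixed charge of transfer agent, so I took one chain begun per pre-initiator, with the agent ending chains and beginning none. Then n equals Y in both flasks, and I expected 9.43 for each, hence neither.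

The forecast instead said blue, with 3.2 for ochre and 4.3 for blue: “I take efficient transfer, so blue is longer”. The flask gave neither, with 9.51 for ochre and 9.25 for blue.

    living end → dead end (k = 0.0240 h⁻¹)
    free monomer → uncatalysed product (k = 0.00600 h⁻¹)
    pre-initiator → initiator (k = 0.590 h⁻¹)
    living end + transfer agent → dead chain (kL = 3.60 L mol⁻¹ h⁻¹)
    free monomer + living end → monomer in chains + living end, rate k5*[living end]*[free monomer] (k = 3.30 L mol⁻¹ h⁻¹)
    free monomer + initiator → living end + monomer in chains (k = 1.60 L mol⁻¹ h⁻¹)

In ochre, the turning of free monomer into monomer in chains had half its turnover up to 10.0 d behind it by 0.117 d, and by 5.00 d living end stood at 0 M and pre-initiator at 0%, with 51.8% of the transfer agent left. From then to 10.0 d, uncatalysed product rose from 27.4% to 40.2% while monomer in chains held at 47.6%. Dead chain and dead end together came to 0.120 M in ochre and 0.200 M in blue, against 120 mM and 200 mM of pre-initiator charged.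

Take ochre's recipe with 0.030 M of pre-initiator. There Y gives 0.283 M of monomer in chains, which is 11.8% of the free monomer charged, and a length of 9.43. The computed flask gave 12.1% and 9.70.

(All runs come from a simulation for substances that don't exist; scatter was added.)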